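(The rate constants are made up; the flask was simulated.)

Time first: this flask runs for 40 h, and I begin with what L does on its way out.

D 1.0 M; time 40 h

    L → Q (k1 = 7.8 × 10⁻⁴ s⁻¹)
    2 L → L2 (k2 = 0.0017 M⁻¹ s⁻¹)
    L + L2 → L.L2 (k3 = 7.1 × 10⁻⁴ M⁻¹ s⁻¹)
    Q ⇌ G (K4 = 24, k4 = 6.6 × 10⁻⁴ s⁻¹)
    D ⇌ L, rate k5*(cs5 - [L]) while solid is left; crystals form when [L] > cs5 (cs5 = 0.93 M, k5 = 8.4 × 10⁻⁴ s⁻¹)

- in percentages every species weighs as the D in it: one L2 counts as two
- in percentages every species weighs as the D in it: one L.L2 counts as three
- for a step with 2 of a species take k times the square, and two of it per event
- as a solid, counted per litre of solution: D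
- at the start none of D is in solution
- run time (flask): 40 h

- the Q standing at 40 h, as a percentage of the D charged
- the G standing at 40 h, as a percentage of the D charged
- amount of Q if the flask were left three thousand times as long, in percent of the D charged

What does the outcome hang on? On how L divides between the first step, towards Q, and the second, which goes with the square of c_L. I set the third step aside, as a start, since its constant 7.1 × 10⁻⁴ M⁻¹ s⁻¹ is smaller than 0.00340 M⁻¹ s⁻¹.

Where do the first two steps draw level? At 0.229 M, the even-split concentration: the c_L at which they remove L equally fast. At a mean c_L, the share taking the first step is the even-split concentration divided by itself plus that mean.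

Which mean? While solid remains, I take c_L as standing where dissolving matches both steps, at 0.297 M, which gives a share of 43.6 %.

And when the solid has gone? That last L falls away, and a straight fall has the mean 0.149 M, giving 60.7 %. Is that mean honest? The curve of the first two steps gives 64.2 %, so the error is 3.5 percentage points on that last 0.297 M of the charge.

Weighted over the charge, the share is 48.7 %. The relaxation half-life of Q and G, 0.280 h, is short against 40 h, so this share is split by the equilibrium constant: Q 1.95 %, G 46.7 %. The steps to the other products are written one way, so for the long wait I commit to Q 1.95 %.

The forecast gave 1.96 %, 47.1 % and 1.96 %, holding that “that 49% is already split 1:24, and waiting longer changes nothing”.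

The flask gives 1.96 %, 47.0 % and 1.96 %.

In this flask the first step has >99.9 % of its turnover behind it at 4.00 h, a time short against 40 h, and Q reads 1.97 % then and 1.96 % at 40.0 h. Q and G together read 49.0 % in this flask, which by the even-split concentration, with the third step set aside, means a mean c_L of 0.239 M, above 0.149 M and below 0.297 M.

For the flask charged with 0.60 M of D, the same even-split concentration gives a share of 52.1 %, so Q 2.08 % and G 50.0 %. That flask gives 2.19 % and 52.5 %.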